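**Plan**

- Retrosynthesis (flavonoid numbering): the last cuts are the three O–benzyl bonds (3, 3', 4'), the 8-O–acetyl bond and the O–methyl bonds at C5 and C8, the latter two via the 5,8-quinone of ring A. The skeletal cut is O1–C2 of ring C, which folds the flavonol back to the isomeric spiro-oxirane of an aurone. The exocyclic C=C then falls to a coumaranone and the ring B aldehyde, and the coumaranone to 1,2,3,5-tetramethoxybenzene and chloroacetyl chloride.
- Forward: ring A is bought, the furanone ring closes by O-alkylation, ring B is joined by aldol condensation, the oxirane is added, and ring C arises last by expansion of the furanone from five to six members.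
- Enabling feature: the C3–OH/C4=O unit of ring C is the enol of a chroman-3,4-dione, which is an isomer of the aurone epoxide. O1 is the phenol oxygen of ring A, and the 4'-oxygen of ring B stabilises positive charge at C2. The C5 oxygen, which steers oxidative chalcone cyclisations towards aurones, does no harm on a route that wants the aurone.
- Stereochemistry: the target is achiral. The Z geometry of the aurone (thermodynamic) and the two oxirane centres (syn oxygen transfer, racemic) are relative only and are erased in the ring expansion.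

Key step: step 5

**Route**

Step 1
Reactants: 1 1,2,3,5-tetramethoxybenzene; 2 chloroacetyl chloride
Product: 4 2-chloro-1-(2-hydroxy-3,4,6-trimethoxyphenyl)ethan-1-one, via tetramethoxy chloroketone 3 (not isolated)
Conditions: AlCl3 (2.5 equiv), CH2Cl2, 0 °C to reflux; then ice/1 M HCl
Reagents that add atoms: none
Why: Friedel–Crafts acylation at one of the two equivalent free positions of 1 is followed in the same flask by AlCl3-mediated cleavage of the ortho methyl ether that is squeezed between the ketone and a second methoxy group (six-membered aluminium chelate, relief of buttressing), the selectivity expected from the analogous acetylation of 1.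

Step 2
Reactants: 4 2-chloro-1-(2-hydroxy-3,4,6-trimethoxyphenyl)ethan-1-one
Product: 5 4,6,7-trimethoxybenzofuran-3(2H)-one
Conditions: NaOAc, EtOH, reflux
Reagents that add atoms: none
Why: Intramolecular Williamson etherification (5-exo-tet) of the phenoxide on the α-chloro ketone is the standard closure to a benzofuran-3(2H)-one.

Step 3
Reactants: 5 4,6,7-trimethoxybenzofuran-3(2H)-one; 6 3,4-bis(benzyloxy)benzaldehyde
Product: 8 (Z)-2-[3,4-bis(benzyloxy)benzylidene]-4,6,7-trimethoxybenzofuran-3(2H)-one, via aldol adduct 7 (not isolated)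
Conditions: KOH, MeOH/THF, 50 °C
Reagents that add atoms: none
Why: Base-mediated aldol condensation of the C2 methylene of the coumaranone with the non-enolisable aldehyde (aurone synthesis) should give, after E1cB loss of water from adduct 7, the thermodynamically preferred Z alkene with the aryl group on the side of the ring oxygen.

Step 4
Reactants: 8 (Z)-2-[3,4-bis(benzyloxy)benzylidene]-4,6,7-trimethoxybenzofuran-3(2H)-one
Product: 9 rac-(2S,3'S)-3'-[3,4-bis(benzyloxy)phenyl]-4,6,7-trimethoxy-3H-spiro[benzofuran-2,2'-oxiran]-3-one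
Conditions: dimethyldioxirane (about 0.07 M in acetone, 1.5 equiv), CH2Cl2, 0 °C to rt; evaporation below 20 °C, used at once
Reagents that add atoms: dimethyldioxirane CC1(C)OO1
Why: Electrophilic epoxidation by a dioxirane transfers oxygen in a concerted syn manner to the electron-rich enol-ether/styrene double bond, so the Z geometry fixes the relative configuration of the two new centres (aryl cis to O1), the absence of any facial bias makes the oxirane racemic, and the only by-product is acetone, so the acid-labile product needs no work-up.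

Step 5
Reactants: 9 rac-(2S,3'S)-3'-[3,4-bis(benzyloxy)phenyl]-4,6,7-trimethoxy-3H-spiro[benzofuran-2,2'-oxiran]-3-one
Product: 11 2-[3,4-bis(benzyloxy)phenyl]-3-hydroxy-5,7,8-trimethoxy-4H-chromen-4-one, via chroman-3,4-dione 10 (not isolated)
Conditions: BF3·OEt2 (0.2 equiv), CH2Cl2, −78 to 0 °C; aq. NaHCO3
Reagents that add atoms: none
Why: Proposed new method: BF3 binds the oxirane oxygen and the benzylic C–O bond ionises to a cation held as a para-quinone-methide oxocarbenium by the 4'-benzyloxy group, leaving a boron-bound hemiketal oxygen on the spiro carbon; this hemiketal collapses to a ketone with cleavage of the old furanone C–O bond, and the freed ring A phenol oxygen captures the cation to form O1–C2, giving dione 10, which enolises to flavonol 11. The closest known reactions are the Auwers ring expansion of aurone dibromides with alkali, which runs through the same hemiketal opening and phenoxide reclosure with bromide as leaving group, and the BF3-induced House-type rearrangement of chalcone epoxides, which begins with the same benzylic ionisation. Ring C closes in a 6-exo-trig mode, the phenol oxygen adding to the trigonal benzylic carbon whose conjugated aryl unit stays outside the new ring. No stereocentre survives: C2 of dione 10 arises racemic from a planar cation and is erased on enolisation, as are both oxirane centres of 9. The step needs oxygen migration to outrun a 1,2-acyl shift (leading to a 3-aryl-4-hydroxycoumarin) and a hydride shift (leading to a 2-aroylcoumaranone), and the substrate secures this through the long-lived donor-stabilised cation, the easy fragmentation of a hemiketal whose leaving group is an ortho-acyl phenoxide, and the irreversible enolisation to the hydrogen-bonded 3-hydroxy-4-pyranone.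

Step 6
Reactants: 11 2-[3,4-bis(benzyloxy)phenyl]-3-hydroxy-5,7,8-trimethoxy-4H-chromen-4-one
Product: 12 3-(benzyloxy)-2-[3,4-bis(benzyloxy)phenyl]-5,7,8-trimethoxy-4H-chromen-4-one
Conditions: BnBr, K2CO3, DMF, rt
Reagents that add atoms: benzyl bromide BrCc1ccccc1
Why: Williamson etherification of the only free hydroxyl (the acidic 3-enol) protects it against the oxidation of step 7 and the acylation of step 9 with a group that leaves in step 10.

Step 7
Reactants: 12 3-(benzyloxy)-2-[3,4-bis(benzyloxy)phenyl]-5,7,8-trimethoxy-4H-chromen-4-one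
Product: 13 3-(benzyloxy)-2-[3,4-bis(benzyloxy)phenyl]-7-methoxy-4H-chromene-4,5,8-trione
Conditions: (NH4)2Ce(NO3)6 (2.5 equiv), MeCN/H2O 4:1, 0 °C
Reagents that add atoms: water O
Why: Oxidative demethylation of a para-dimethoxyarene by tetravalent cerium (two one-electron oxidations, addition of water at the two ipso carbons, loss of two molecules of methanol) should give the 5,8-quinone, because only the C5/C8 pair of ring A is para-disposed, whereas ring B (ortho-dialkoxy, conjugated to the pyranone) and the benzyl ethers are harder to oxidise.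

Step 8
Reactants: 13 3-(benzyloxy)-2-[3,4-bis(benzyloxy)phenyl]-7-methoxy-4H-chromene-4,5,8-trione
Product: 14 3-(benzyloxy)-2-[3,4-bis(benzyloxy)phenyl]-5,8-dihydroxy-7-methoxy-4H-chromen-4-one
Conditions: Na2S2O4, EtOAc/H2O, rt, argon
Reagents that add atoms: none
Why: Two-electron reduction of the quinone by dithionite in a two-phase system should give the hydroquinone, nothing else in the molecule being reducible under these conditions.

Step 9
Reactants: 14 3-(benzyloxy)-2-[3,4-bis(benzyloxy)phenyl]-5,8-dihydroxy-7-methoxy-4H-chromen-4-one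
Product: 15 3-(benzyloxy)-2-[3,4-bis(benzyloxy)phenyl]-5-hydroxy-7-methoxy-4-oxo-4H-chromen-8-yl acetate
Conditions: Ac2O (1.1 equiv), pyridine, CH2Cl2, 0 °C, argon
Reagents that add atoms: acetic anhydride CC(=O)OC(C)=O
Why: Chemoselective O-acetylation is expected because the 5-hydroxyl is locked in a hydrogen bond to the C4 carbonyl and is a poor nucleophile, so one equivalent of anhydride at 0 °C should acylate only the free 8-hydroxyl.

Step 10
Reactants: 15 3-(benzyloxy)-2-[3,4-bis(benzyloxy)phenyl]-5-hydroxy-7-methoxy-4-oxo-4H-chromen-8-yl acetate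
Product: 16 2-(3,4-dihydroxyphenyl)-3,5-dihydroxy-7-methoxy-4-oxo-4H-chromen-8-yl acetate (gossypetin 7-methyl ether 8-acetate)
Conditions: H2 (1 atm), 10% Pd/C, EtOAc/THF, rt
Reagents that add atoms: none
Why: Hydrogenolysis of the three benzyl ethers over Pd/C under neutral, non-nucleophilic conditions should leave the aryl acetate, the methyl ether and the chromone C2=C3 bond untouched.

**Compound list**

1 | 1,2,3,5-tetramethoxybenzene | COc1cc(OC)c(OC)c(OC)c1 | starting material
2 | chloroacetyl chloride | O=C(Cl)CCl | starting material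
3 | 2-chloro-1-(2,3,4,6-tetramethoxyphenyl)ethan-1-one (not isolated) | COc1cc(OC)c(C(=O)CCl)c(OC)c1OC | intermediate
4 | 2-chloro-1-(2-hydroxy-3,4,6-trimethoxyphenyl)ethan-1-one | COc1cc(OC)c(C(=O)CCl)c(O)c1OC | intermediate
5 | 4,6,7-trimethoxybenzofuran-3(2H)-one | COc1cc(OC)c2C(=O)COc2c1OC | intermediate
6 | 3,4-bis(benzyloxy)benzaldehyde | O=Cc1ccc(OCc2ccccc2)c(OCc2ccccc2)c1 | starting material
7 | 2-{[3,4-bis(benzyloxy)phenyl](hydroxy)methyl}-4,6,7-trimethoxybenzofuran-3(2H)-one (racemic diastereomer mixture, not isolated) | COc1cc(OC)c2C(=O)C(C(O)c3ccc(OCc4ccccc4)c(OCc4ccccc4)c3)Oc2c1OC | intermediate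
8 | (Z)-2-[3,4-bis(benzyloxy)benzylidene]-4,6,7-trimethoxybenzofuran-3(2H)-one | COc1cc(OC)c2C(=O)/C(=C/c3ccc(OCc4ccccc4)c(OCc4ccccc4)c3)Oc2c1OC | intermediate
9 | rac-(2S,3'S)-3'-[3,4-bis(benzyloxy)phenyl]-4,6,7-trimethoxy-3H-spiro[benzofuran-2,2'-oxiran]-3-one (aryl cis to the ring oxygen; racemic, one enantiomer drawn) | COc1cc(OC)c2C(=O)[C@@]3(O[C@H]3c4ccc(OCc5ccccc5)c(OCc5ccccc5)c4)Oc2c1OC | intermediate
10 | 2-[3,4-bis(benzyloxy)phenyl]-5,7,8-trimethoxychromane-3,4-dione (racemic, not isolated) | COc1cc(OC)c2C(=O)C(=O)C(c3ccc(OCc4ccccc4)c(OCc4ccccc4)c3)Oc2c1OC | intermediate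
11 | 2-[3,4-bis(benzyloxy)phenyl]-3-hydroxy-5,7,8-trimethoxy-4H-chromen-4-one | COc1cc(OC)c2c(=O)c(O)c(-c3ccc(OCc4ccccc4)c(OCc4ccccc4)c3)oc2c1OC | intermediate
12 | 3-(benzyloxy)-2-[3,4-bis(benzyloxy)phenyl]-5,7,8-trimethoxy-4H-chromen-4-one | COc1cc(OC)c2c(=O)c(OCc3ccccc3)c(-c3ccc(OCc4ccccc4)c(OCc4ccccc4)c3)oc2c1OC | intermediate
13 | 3-(benzyloxy)-2-[3,4-bis(benzyloxy)phenyl]-7-methoxy-4H-chromene-4,5,8-trione | COC1=CC(=O)C2=C(C1=O)OC(c1ccc(OCc3ccccc3)c(OCc3ccccc3)c1)=C(OCc1ccccc1)C2=O | intermediate
14 | 3-(benzyloxy)-2-[3,4-bis(benzyloxy)phenyl]-5,8-dihydroxy-7-methoxy-4H-chromen-4-one | COc1cc(O)c2c(=O)c(OCc3ccccc3)c(-c3ccc(OCc4ccccc4)c(OCc4ccccc4)c3)oc2c1O | intermediate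
15 | 3-(benzyloxy)-2-[3,4-bis(benzyloxy)phenyl]-5-hydroxy-7-methoxy-4-oxo-4H-chromen-8-yl acetate | COc1cc(O)c2c(=O)c(OCc3ccccc3)c(-c3ccc(OCc4ccccc4)c(OCc4ccccc4)c3)oc2c1OC(C)=O | intermediate
16 | 2-(3,4-dihydroxyphenyl)-3,5-dihydroxy-7-methoxy-4-oxo-4H-chromen-8-yl acetate (gossypetin 7-methyl ether 8-acetate) | COc1cc(O)c2c(=O)c(O)c(-c3ccc(O)c(O)c3)oc2c1OC(C)=O | target

**Count and risks**

Total step count: 10. Longest linear sequence: 10 steps (1 to 16); compounds 2 and 6 are purchased.

Steps most likely to fail:

1. Step 5 (the step labelled as a proposed new method). After benzylic ionisation the acyl carbon or a hydride may migrate faster than the ring oxygen, the cation may be intercepted by traces of water, or boron may be held by the chelating product so that turnover stops. The fallback uses known chemistry only and gives up the ring expansion; it sets out from 1 and 6 and rejoins the route at 11. Acetylation of 1 with acetyl chloride and AlCl3 gives 1-(2,3,4,6-tetramethoxyphenyl)ethan-1-one F1, which loses its flanked ortho methyl group in the same flask to give 1-(2-hydroxy-3,4,6-trimethoxyphenyl)ethan-1-one F2. Claisen–Schmidt condensation of F2 with 6 (KOH, EtOH) should give (E)-3-[3,4-bis(benzyloxy)phenyl]-1-(2-hydroxy-3,4,6-trimethoxyphenyl)prop-2-en-1-one F3. Oxidative cyclisation with catalytic I2 in DMSO at 130 °C should give 2-[3,4-bis(benzyloxy)phenyl]-5,7,8-trimethoxy-4H-chromen-4-one F4. Dimethyldioxirane should convert F4 into its 2,3-epoxide, 2-[3,4-bis(benzyloxy)phenyl]-2,3-epoxy-5,7,8-trimethoxychroman-4-one F5, which opens to 11 with catalytic TsOH.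

2. Step 7. Electron transfer from ring B or from the benzylic positions may compete with that from ring A, and the quinone may be attacked further by water or by the oxidant. The fallback replaces the one-electron oxidation of a bis-ether by a two-electron oxidation of a phenol; it sets out from 11 and rejoins at 13. MgI2·OEt2 in toluene/Et2O should cleave only the chelated 5-methyl ether to give 2-[3,4-bis(benzyloxy)phenyl]-3,5-dihydroxy-7,8-dimethoxy-4H-chromen-4-one F6. BnBr (1.05 equiv) and K2CO3 in acetone should alkylate the 3-hydroxyl and leave the hydrogen-bonded 5-hydroxyl, giving 3-(benzyloxy)-2-[3,4-bis(benzyloxy)phenyl]-5-hydroxy-7,8-dimethoxy-4H-chromen-4-one F7. PhI(OAc)2 in MeCN/H2O at 0 °C should then oxidise the para-methoxyphenol to quinone 13 with loss of methanol.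

3. Step 9. Acylation may spill over to the 5-hydroxyl, and the hydroquinone may be reoxidised by air in the basic medium before it is acylated. The fallback masks the 5-hydroxyl and the C4 carbonyl as a temporary boron chelate; it sets out from 14 and rejoins at 15. BF3·OEt2 in CH2Cl2 should give the difluoroboron chelate of 14 (BF2 bridging the C5 oxygen and the C4 carbonyl oxygen) F8. Ac2O, Et3N and catalytic DMAP should acetylate its only free hydroxyl to give the difluoroboron chelate of 15 F9, and brief warming in aqueous MeOH should release 15.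

**Further compounds**

F1 | step 5 | 1-(2,3,4,6-tetramethoxyphenyl)ethan-1-one | COc1cc(OC)c(C(C)=O)c(OC)c1OC
F2 | step 5 | 1-(2-hydroxy-3,4,6-trimethoxyphenyl)ethan-1-one | COc1cc(OC)c(C(C)=O)c(O)c1OC
F3 | step 5 | (E)-3-[3,4-bis(benzyloxy)phenyl]-1-(2-hydroxy-3,4,6-trimethoxyphenyl)prop-2-en-1-one | COc1cc(OC)c(C(=O)/C=C/c2ccc(OCc3ccccc3)c(OCc3ccccc3)c2)c(O)c1OC
F4 | step 5 | 2-[3,4-bis(benzyloxy)phenyl]-5,7,8-trimethoxy-4H-chromen-4-one | COc1cc(OC)c2c(=O)cc(-c3ccc(OCc4ccccc4)c(OCc4ccccc4)c3)oc2c1OC
F5 | step 5 | 2-[3,4-bis(benzyloxy)phenyl]-2,3-epoxy-5,7,8-trimethoxychroman-4-one (cis-fused, racemic, one enantiomer drawn) | COc1cc(OC)c2C(=O)[C@H]3O[C@@]3(c3ccc(OCc4ccccc4)c(OCc4ccccc4)c3)Oc2c1OC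
F6 | step 7 | 2-[3,4-bis(benzyloxy)phenyl]-3,5-dihydroxy-7,8-dimethoxy-4H-chromen-4-one | COc1cc(O)c2c(=O)c(O)c(-c3ccc(OCc4ccccc4)c(OCc4ccccc4)c3)oc2c1OC
F7 | step 7 | 3-(benzyloxy)-2-[3,4-bis(benzyloxy)phenyl]-5-hydroxy-7,8-dimethoxy-4H-chromen-4-one | COc1cc(O)c2c(=O)c(OCc3ccccc3)c(-c3ccc(OCc4ccccc4)c(OCc4ccccc4)c3)oc2c1OC
F8 | step 9 | difluoroboron chelate of 14 (BF2 bridging the C5 oxygen and the C4 carbonyl oxygen, 8-hydroxyl free) | COc1cc2c3c(c1O)OC(c1ccc(OCc4ccccc4)c(OCc4ccccc4)c1)=C(OCc1ccccc1)C3=[O+][B-](F)(F)O2
F9 | step 9 | difluoroboron chelate of 15 (BF2 bridging the C5 oxygen and the C4 carbonyl oxygen, 8-acetate) | COc1cc2c3c(c1OC(C)=O)OC(c1ccc(OCc4ccccc4)c(OCc4ccccc4)c1)=C(OCc1ccccc1)C3=[O+][B-](F)(F)O2
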